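## Structural features

The target is a flavonol: a 2-aryl-3-hydroxychromen-4-one in which the pyranone ring C (O1, C2, C3, C4) is fused through C4a and C8a to the benzo ring A and carries at C2 the 3-hydroxy-4-methoxyphenyl ring B. Ring A has no hydrogen left: C5 bears a hydroxyl that is hydrogen-bonded to the C4 carbonyl, C6 and C8 each bear a 3-methylbut-2-enyl (prenyl) chain, and C7 bears a methoxyl. There is no stereocentre and no alkene geometry to control, because each side-chain alkene ends in two methyl groups. The fragile parts are the two trisubstituted alkenes, which sit ortho to oxygen and can close to chromans or add electrophiles under acid, halogen, peracid or hydrogenation conditions, and the 3-hydroxy-4-pyranone, which is prone to autoxidation in base. The real difficulty is twofold: a hexasubstituted, oxygen-rich ring A with a fixed pattern of one free hydroxyl, one methyl ether and two prenyl groups, and a C3 oxygen that must be introduced without any oxidant meeting the prenyl alkenes. The feature the plan exploits is the local symmetry of ring A: the substituents at C6, C7 and C8 are mirror images about the axis through C7 and C4a, and C4a lies between the two oxygen-bearing carbons C5 and C8a. With ring C removed, ring A is a resorcinol whose two hydroxyls (later O1 and the C5 hydroxyl) are equivalent and whose only ring CH is the later C4a, so a C4–C3–C2 unit that already carries the C3 oxygen can be fused on in one orientation only.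

## Logic of the disconnections

17 to 16: the two ester C–O bonds that join benzoyl groups to O3 and to the ring B oxygen are cut. The last step must be free of acid, oxidant and reductant, and activated benzoates (one enol ester, one aryl ester) fall off under weak base in methanol. Using the same acyl group at both oxygens means that any acyl transfer among hydroxyls earlier in the route is erased here. The forward step needs only exclusion of air, because the freed flavonol is oxidisable in base.

16 to 6 and 13: the C4–C4a and O1–C2 bonds are cut, which removes ring C and splits the molecule into two fragments of similar size. The cut is placed here because 6 has a single ring CH between two equivalent hydroxyls, so no regiochemical question arises, and because 13 brings the C3 oxygen at the correct oxidation level, so no late oxidation is needed. The forward step must acylate carbon rather than condense in the coumarin sense, and it must do so without acid so that the ortho-prenyl phenols survive.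

6 to 4 (through 5): a carboxyl ester is added back at the ring CH of 6, that is, a ring C–C bond is cut in the forward sense. This carbon is the most nucleophilic position of the resorcinol and must be blocked while the prenyl groups go on. An ester is the blocking group that can be removed by base alone, through hydrolysis and loss of CO2 from 5. The forward step demands hydrolysis of a hindered, electron-rich ester without air and without strong acid.

4 to 2 and 3: the two aryl–CH2 bonds at the carbons that become C6 and C8 are cut. These are the only open ring positions of 2, both ortho to a phenoxide oxygen, so a double C-alkylation that consumes two equivalents of 3 delivers the whole carbon skeleton of ring A in one operation. The forward step must favour carbon over oxygen alkylation, react at the primary carbon of 3, and stop after two alkylations.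

2 to 1: the O–CH3 bond at the oxygen para to the ester is cut. In 1 this hydroxyl is the only one not tied to the ester carbonyl by a hydrogen bond, so it can be alkylated selectively. The demand is mono-methylation.

13 to 12: the bond between the α-carbon and the benzoyloxy oxygen is cut. The future C3 oxygen is installed at the active methylene by an electrophilic benzoyloxy donor, at a stage where no prenyl alkene is present. The forward step must stop at mono-substitution.

12 to 8 and 9 (through 10 and 11): the bond between the aroyl carbon and the methylene carbon is cut, a two-carbon homologation of an aromatic acid by a malonate half ester. The conditions must be mild enough to keep the aryl benzoate.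

8 to 7: the O–C(=O)Ph bond is cut. The ring B phenol is masked as the same benzoate that is used at C3, so a single final operation frees both.

## Other disconnections considered

Alternative 1: The cut runs through C4a–C4 and C4–C3, so that C4 is supplied by carbon monoxide A4. The aryl iodide 2-iodo-5-methoxy-1,3-bis(methoxymethoxy)-4,6-bis(3-methylbut-2-enyl)benzene A2, A4 and the sodium enolate of 2-(methoxymethoxy)-1-[4-methoxy-3-(methoxymethoxy)phenyl]ethanone A3 would be joined with Pd(dba)2 (zerovalent palladium) and Xantphos to the open-chain diketone A1. Acid would then have to remove four methoxymethyl groups and close ring C.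
- In its favour: the coupling runs far below the temperature of a thermal annulation, and the diketone connectivity leaves no coumarin option at all. On both points it is better than the chosen plan. A2 would come from 6 by iodination at its only ring CH, so the two plans are equal in their reliance on the same ring A chemistry.
- Against it: the iodine of A2 is flanked by two acetal ethers on a fully substituted, electron-rich ring, which should slow oxidative addition and acyl transfer. The enolate of A3 is α-oxygenated and gives a crowded, acidic 2-substituted diketone. The final acid treatment is exactly what ortho-prenyl phenols tolerate least.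
- Step economy: from 6 it needs iodination, protection, coupling and deprotection with cyclisation, where the chosen plan needs annulation and methanolysis, and A3 needs its own preparation.

Alternative 2: Here ring A itself is cut, at C5–C6 and C7–C8. 2-(3-Methylbut-2-enyl)-3-(triisopropylsilyloxy)cyclobut-2-en-1-one A6 and 1-methoxy-5-methylhex-4-en-1-yne A7 would be heated in toluene. The sequence is 4π opening of A6 to a vinylketene, [2+2] addition to A7, 4π opening of the new vinylcyclobutenone, then 6π closure and tautomerisation to the mono-silylated resorcinol A5.
- In its favour: each prenyl group arrives on a small fragment, so there is no competition between oxygen and carbon alkylation of a phenoxide and no blocking ester, and the polarisation of the alkynyl ether fixes the substitution pattern. On certainty of prenyl placement it is better than the chosen plan, and its temperature is lower.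
- Against it: it solves only the ring A problem. After desilylation to 6, ring C must still be built, for instance by the annulation of step 7, so it replaces steps 1 to 3 and does not replace the strategy. The differentiation of the two oxygens in A5 is of no use for a symmetric annulation.
- Step economy: A6 and A7 are sensitive, not commercial and each need several steps, so three simple steps would be exchanged for roughly twice as many. Both plans are equal in having no stereochemical issue.

Alternative 3: The two side-chain alkenes are cut. The 6,8-diallyl flavonol triacetate A9 would undergo double cross-metathesis with excess 2-methylbut-2-ene A10 under RuCl2(CHPh)(PCy3)(H2IMes), the second-generation Grubbs catalyst, to give the diprenyl triacetate A8, and deacetylation would follow.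
- In its favour: allyl groups cannot ionise to tertiary cations, so the flavonol core could be assembled under acidic, hot or oxidising conditions. They are also installed regiospecifically by O-allylation and Claisen rearrangement. On robustness of intermediates and on the way the side-chain C–C bonds are made it is better than the chosen plan. The final deacylation is of the same kind as step 8, so the plans are equal there.
- Against it: two alkenes must both be converted completely, and partly converted or but-2-enyl products would be close in polarity to A8. An extra acetylation is needed and the ruthenium step comes late.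
- Step economy: it is three to four steps longer and less convergent. The chosen plan accepts more thermal risk in exchange for brevity, and this alternative is the source of the fallback for step 7.

Key step: step 7

Assumption: mapping the annulation atom by atom (ring CH of 6 to C4a, ester carbon of 13 to C4, α-carbon to C3, ketone carbon to C2) reproduces the substitution pattern of 17, so the structures of 6, 13 and 16 need no correction; positional benzoate isomers that may accompany 16 are taken to converge on 17 in step 8.

## Route

Step 1
Reactants: 1 methyl 2,4,6-trihydroxybenzoate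
Product: 2 methyl 2,6-dihydroxy-4-methoxybenzoate
Conditions: Me2SO4 (1.0 equiv), K2CO3 (1.0 equiv), acetone, 0 °C to rt
Reagents that add atoms: dimethyl sulfate, COS(=O)(=O)OC
Why: Williamson O-methylation; the 4-hydroxyl is para to the ester and is the only one not hydrogen-bonded to the ester carbonyl, so it is the most acidic and accessible and one equivalent of base and alkylating agent should methylate it selectively.

Step 2
Reactants: 2 methyl 2,6-dihydroxy-4-methoxybenzoate; 3 prenyl bromide (1-bromo-3-methylbut-2-ene), of which two equivalents are consumed
Product: 4 methyl 2,6-dihydroxy-4-methoxy-3,5-bis(3-methylbut-2-enyl)benzoate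
Conditions: 3 (2.3 equiv in all, slow addition), 10% aq. KOH, 0 °C to rt, Ar
Reagents that add atoms: prenyl bromide (the second equivalent of 3, which supplies the second prenyl group), CC(C)=CCBr
Why: Two-fold ortho C-alkylation of a phenoxide (C-prenylation) in water, where solvation of the oxygens steers the dianion to react at carbon; only C3 and C5 are open because the ester occupies the carbon between the hydroxyls, so one molecule of 3 is taken up at each, and SN2 attack at the primary carbon of 3 keeps the 3-methylbut-2-enyl connectivity.

Step 3
Reactants: 4 methyl 2,6-dihydroxy-4-methoxy-3,5-bis(3-methylbut-2-enyl)benzoate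
Product: 6 5-methoxy-4,6-bis(3-methylbut-2-enyl)benzene-1,3-diol, via 2,6-dihydroxy-4-methoxy-3,5-diprenylbenzoic acid 5 (not isolated)
Conditions: KOH (6 equiv), EtOH/H2O 1:1, reflux, Ar; cool, AcOH to pH 5–6, 50 °C until gas evolution ends
Reagents that add atoms: none
Why: Ester saponification followed by protodecarboxylation of an electron-rich 2,6-dihydroxybenzoic acid (ipso protonation, then loss of CO2), the usual way to remove a carboxyl blocking group from a resorcinol that carries acid-sensitive alkenes; the medium never becomes strongly acidic, so the prenyl groups should survive.

Step 4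
Reactants: 7 isovanillic acid (3-hydroxy-4-methoxybenzoic acid)
Product: 8 3-(benzoyloxy)-4-methoxybenzoic acid
Conditions: BzCl (1.1 equiv), 2 M aq. NaOH, 0 °C; then HCl to pH 2, filter
Reagents that add atoms: benzoyl chloride, O=C(Cl)c1ccccc1
Why: Schotten–Baumann O-benzoylation of the phenoxide; any mixed anhydride formed at the carboxylate is hydrolysed in the aqueous base, and acidification precipitates the acid.

Step 5
Reactants: 8 3-(benzoyloxy)-4-methoxybenzoic acid; 9 potassium ethyl malonate (potassium 3-ethoxy-3-oxopropanoate)
Product: 12 ethyl 3-[3-(benzoyloxy)-4-methoxyphenyl]-3-oxopropanoate, via 3-(benzoyloxy)-4-methoxybenzoyl chloride 10 (not isolated), via acylmalonic half ester 11 (not isolated)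
Conditions: (COCl)2, cat. DMF, CH2Cl2, 0 °C to rt, evaporate; then 9 (2 equiv), MgCl2, Et3N, MeCN, 0 °C to rt; 1 M HCl work-up
Reagents that add atoms: oxalyl chloride, O=C(Cl)C(=O)Cl (supplies the chlorine of 10 only; none of its atoms remain in 12)
Why: Acid chloride formation followed by C-acylation of the magnesium enolate of the malonate half ester (a Masamune–Brooks-type homologation run on the acid chloride) and decarboxylation of 11 on acidification; the weak base and soft nucleophile should leave the aryl benzoate intact.

Step 6
Reactants: 12 ethyl 3-[3-(benzoyloxy)-4-methoxyphenyl]-3-oxopropanoate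
Product: 13 ethyl 2-(benzoyloxy)-3-[3-(benzoyloxy)-4-methoxyphenyl]-3-oxopropanoate (racemic)
Conditions: NaH (1.0 equiv), THF, 0 °C; enolate added to (BzO)2 (1.0 equiv), THF, −20 to 0 °C
Reagents that add atoms: dibenzoyl peroxide, O=C(OOC(=O)c1ccccc1)c1ccccc1
Why: Electrophilic α-benzoyloxylation of a β-ketoester enolate by attack on the O–O bond of a diacyl peroxide, a known oxygenation of 1,3-dicarbonyl enolates; one equivalent of base and inverse addition should limit double substitution, and the new stereocentre is formed racemic and disappears in step 7.

Step 7
Reactants: 6 5-methoxy-4,6-bis(3-methylbut-2-enyl)benzene-1,3-diol; 13 ethyl 2-(benzoyloxy)-3-[3-(benzoyloxy)-4-methoxyphenyl]-3-oxopropanoate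
Product: 16 3-(benzoyloxy)-2-[3-(benzoyloxy)-4-methoxyphenyl]-5-hydroxy-7-methoxy-6,8-bis(3-methylbut-2-enyl)chromen-4-one, via α-benzoyloxy aroylketene 14 (not isolated), via open-chain aryl diketone 15 (not isolated)
Conditions: 13 (1.5 equiv), Ph2O (degassed, concentrated), Ar sweep, 200–220 °C, 30–60 min, no catalyst
Reagents that add atoms: none
Why: This is the Mentzer pyrone synthesis, the thermal catalyst-free condensation of an electron-rich phenol with a β-ketoester to a chromone, whose classical scope includes α-substituted ketoesters that give 3-substituted chromones. Heat expels ethanol from the chelated enol of 13 to give the α-oxoketene 14, which is captured reversibly at phenolic oxygen but irreversibly at the one ring carbon of 6 that is ortho to both hydroxyls and para to the methoxyl, forming the C4–C4a bond and the diketone 15. Either of the two equivalent hydroxyls of 15 then adds to the aryl ketone carbonyl in a 6-exo-trig closure and the hemiketal loses water, which forms the O1–C2 bond and the 4-pyranone of ring C and leaves the other hydroxyl as the chelated C5 hydroxyl. No stereocentre is created, since the racemic α-carbon of 13 becomes the sp2 carbon C3 of 16. The selectivity needed is chromone over coumarin closure together with a single regiochemistry: without acid the aryl ketone is not activated towards attack by the ring carbon, the α-benzoyloxy group crowds that ketone further, and the mirror symmetry of 6 makes both possible oxygen closures identical. Neutral conditions, an argon sweep that carries off ethanol and water as they form, and a short heating time are chosen to keep the ortho-prenyl phenols from closing to chromans. Migration of benzoyl groups among the hydroxyls during heating is tolerable because step 8 removes every benzoate.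

Step 8
Reactants: 16 3-(benzoyloxy)-2-[3-(benzoyloxy)-4-methoxyphenyl]-5-hydroxy-7-methoxy-6,8-bis(3-methylbut-2-enyl)chromen-4-one
Product: 17 3,5-dihydroxy-2-(3-hydroxy-4-methoxyphenyl)-7-methoxy-6,8-bis(3-methylbut-2-enyl)chromen-4-one
Conditions: K2CO3 (3 equiv), MeOH (degassed), Ar, 0 °C to rt; AcOH to pH 6
Reagents that add atoms: none
Why: Base-mediated methanolysis (transesterification) of an enol benzoate and an aryl benzoate, both activated esters; methyl ethers and prenyl alkenes are inert to methoxide, and exclusion of air protects the 3-hydroxypyranone from autoxidation.

## Compound list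

1 | methyl 2,4,6-trihydroxybenzoate | COC(=O)c1c(O)cc(O)cc1O | starting material
2 | methyl 2,6-dihydroxy-4-methoxybenzoate | COC(=O)c1c(O)cc(OC)cc1O | intermediate
3 | prenyl bromide (1-bromo-3-methylbut-2-ene) | CC(C)=CCBr | starting material
4 | methyl 2,6-dihydroxy-4-methoxy-3,5-bis(3-methylbut-2-enyl)benzoate | COC(=O)c1c(O)c(CC=C(C)C)c(OC)c(CC=C(C)C)c1O | intermediate
5 | 2,6-dihydroxy-4-methoxy-3,5-bis(3-methylbut-2-enyl)benzoic acid | OC(=O)c1c(O)c(CC=C(C)C)c(OC)c(CC=C(C)C)c1O | intermediate (not isolated)
6 | 5-methoxy-4,6-bis(3-methylbut-2-enyl)benzene-1,3-diol | COc1c(CC=C(C)C)c(O)cc(O)c1CC=C(C)C | intermediate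
7 | isovanillic acid (3-hydroxy-4-methoxybenzoic acid) | COc1ccc(C(=O)O)cc1O | starting material
8 | 3-(benzoyloxy)-4-methoxybenzoic acid | COc1ccc(C(=O)O)cc1OC(=O)c1ccccc1 | intermediate
9 | potassium ethyl malonate (potassium 3-ethoxy-3-oxopropanoate) | CCOC(=O)CC(=O)[O-].[K+] | starting material
10 | 3-(benzoyloxy)-4-methoxybenzoyl chloride | COc1ccc(C(Cl)=O)cc1OC(=O)c1ccccc1 | intermediate (not isolated)
11 | 2-[3-(benzoyloxy)-4-methoxybenzoyl]-3-ethoxy-3-oxopropanoic acid (acylmalonic half ester, racemic) | CCOC(=O)C(C(=O)O)C(=O)c1ccc(OC)c(OC(=O)c2ccccc2)c1 | intermediate (not isolated)
12 | ethyl 3-[3-(benzoyloxy)-4-methoxyphenyl]-3-oxopropanoate | CCOC(=O)CC(=O)c1ccc(OC)c(OC(=O)c2ccccc2)c1 | intermediate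
13 | ethyl 2-(benzoyloxy)-3-[3-(benzoyloxy)-4-methoxyphenyl]-3-oxopropanoate (racemic, enolizable) | CCOC(=O)C(OC(=O)c1ccccc1)C(=O)c1ccc(OC)c(OC(=O)c2ccccc2)c1 | intermediate
14 | 2-(benzoyloxy)-3-[3-(benzoyloxy)-4-methoxyphenyl]-3-oxoprop-1-en-1-one (α-benzoyloxy aroylketene) | O=C=C(OC(=O)c1ccccc1)C(=O)c1ccc(OC)c(OC(=O)c2ccccc2)c1 | intermediate (not isolated)
15 | 2-(benzoyloxy)-1-[3-(benzoyloxy)-4-methoxyphenyl]-3-[2,6-dihydroxy-4-methoxy-3,5-bis(3-methylbut-2-enyl)phenyl]propane-1,3-dione (racemic, enolizable) | COc1ccc(C(=O)C(OC(=O)c2ccccc2)C(=O)c2c(O)c(CC=C(C)C)c(OC)c(CC=C(C)C)c2O)cc1OC(=O)c1ccccc1 | intermediate (not isolated)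
16 | 3-(benzoyloxy)-2-[3-(benzoyloxy)-4-methoxyphenyl]-5-hydroxy-7-methoxy-6,8-bis(3-methylbut-2-enyl)chromen-4-one | COc1ccc(-c2oc3c(CC=C(C)C)c(OC)c(CC=C(C)C)c(O)c3c(=O)c2OC(=O)c2ccccc2)cc1OC(=O)c1ccccc1 | intermediate
17 | 3,5-dihydroxy-2-(3-hydroxy-4-methoxyphenyl)-7-methoxy-6,8-bis(3-methylbut-2-enyl)chromen-4-one | COc1ccc(-c2oc3c(CC=C(C)C)c(OC)c(CC=C(C)C)c(O)c3c(=O)c2O)cc1O | target

## Step count and risks

Total: 8 steps. Longest linear sequence: 5 steps (1, 2, 3, 7, 8 or 4, 5, 6, 7, 8).

Step 7 (key step). The most likely failure is loss of the prenyl alkenes through ring closure onto the neighbouring hydroxyls. This could happen once traces of benzoic acid arise from the benzoates and the water of condensation above 200 °C. A second weakness is thermal acyl migration within 13 before it has lost ethanol, which would divert it from ketene formation. The argon sweep, the short heating time and taking crude material straight into step 8 are condition-level measures already built in. The fallback masks the prenyl groups as allyl groups through the thermal step; it sets out from 2 and returns at 16. Both hydroxyls of 2 are O-allylated (allyl bromide, K2CO3, DMF) to methyl 4-methoxy-2,6-bis(prop-2-enyloxy)benzoate F1. A double aromatic Claisen rearrangement in N,N-diethylaniline at about 190 °C moves each allyl group to its only free ortho carbon and gives methyl 2,6-dihydroxy-4-methoxy-3,5-di(prop-2-enyl)benzoate F2. Saponification and decarboxylation as in step 3 pass through 2,6-dihydroxy-4-methoxy-3,5-di(prop-2-enyl)benzoic acid F3 to 5-methoxy-4,6-di(prop-2-enyl)benzene-1,3-diol F4. Thermal annulation of F4 with 13, which can now be heated longer because allyl groups cannot form chromans by way of tertiary cations, runs through 14 and the diketone 2-(benzoyloxy)-1-[3-(benzoyloxy)-4-methoxyphenyl]-3-[2,6-dihydroxy-4-methoxy-3,5-di(prop-2-enyl)phenyl]propane-1,3-dione F5 and gives 3-(benzoyloxy)-2-[3-(benzoyloxy)-4-methoxyphenyl]-5-hydroxy-7-methoxy-6,8-di(prop-2-enyl)chromen-4-one F6. Double cross-metathesis of F6 with excess 2-methylbut-2-ene under RuCl2(CHPh)(PCy3)(H2IMes), the second-generation Grubbs catalyst, in CH2Cl2 converts both allyl groups to prenyl groups and delivers 16.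

Step 2. Alkylation at oxygen, and a further alkylation at an already substituted carbon with loss of aromaticity, may compete with the two-fold ortho C-alkylation, and the reaction may also stall after the first prenyl group has gone on. The 4-methoxy dianion is a weaker carbon nucleophile than a phloroglucinol trianion, and 3 is a reactive, unselective electrophile. The fallback replaces phenoxide alkylation by cross-coupling; it sets out from 2 and returns at 4. Bromination at the two open ring positions (N-bromosuccinimide, 2 equiv, MeCN, 0 °C) gives methyl 3,5-dibromo-2,6-dihydroxy-4-methoxybenzoate F7. A double Stille coupling with tributyl(3-methylbut-2-enyl)stannane and Pd(PPh3)4 in DMF at 90–100 °C, in which the allylic partner couples at its unsubstituted terminus, gives 4.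

Step 6. Proton exchange between the product and unreacted enolate can lead to a second benzoyloxylation and leave starting material behind, and the enolate may also attack the aryl benzoate. The fallback goes through a halide; it sets out from 12 and returns at 13. α-Bromination (N-bromosuccinimide, cat. NH4OAc, Et2O, rt) gives ethyl 2-bromo-3-[3-(benzoyloxy)-4-methoxyphenyl]-3-oxopropanoate F8. SN2 displacement with potassium benzoate in DMF at rt gives 13.

Step 3. Acyl substitution at the ester may be slow, because the carbonyl is flanked by two phenoxides that both shield and deactivate it. Long heating in base exposes the electron-rich resorcinol to oxidative degradation. The fallback cleaves the alkyl–oxygen bond and not the acyl–oxygen bond; it sets out from 4 and returns at 6 through 5. LiI in refluxing pyridine demethylates the ester by SN2 attack at the methyl group, helped by the good leaving-group ability of a 2,6-dihydroxybenzoate. The resulting carboxylate is brought to pH 5–6 and loses CO2 on gentle warming to give 6. No new compound is involved.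

## Further compounds

F1 | step 7 | methyl 4-methoxy-2,6-bis(prop-2-enyloxy)benzoate | COC(=O)c1c(OCC=C)cc(OC)cc1OCC=C
F2 | step 7 | methyl 2,6-dihydroxy-4-methoxy-3,5-di(prop-2-enyl)benzoate | COC(=O)c1c(O)c(CC=C)c(OC)c(CC=C)c1O
F3 | step 7 | 2,6-dihydroxy-4-methoxy-3,5-di(prop-2-enyl)benzoic acid | OC(=O)c1c(O)c(CC=C)c(OC)c(CC=C)c1O
F4 | step 7 | 5-methoxy-4,6-di(prop-2-enyl)benzene-1,3-diol | COc1c(CC=C)c(O)cc(O)c1CC=C
F5 | step 7 | 2-(benzoyloxy)-1-[3-(benzoyloxy)-4-methoxyphenyl]-3-[2,6-dihydroxy-4-methoxy-3,5-di(prop-2-enyl)phenyl]propane-1,3-dione (racemic, enolizable) | COc1ccc(C(=O)C(OC(=O)c2ccccc2)C(=O)c2c(O)c(CC=C)c(OC)c(CC=C)c2O)cc1OC(=O)c1ccccc1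
F6 | step 7 | 3-(benzoyloxy)-2-[3-(benzoyloxy)-4-methoxyphenyl]-5-hydroxy-7-methoxy-6,8-di(prop-2-enyl)chromen-4-one | COc1ccc(-c2oc3c(CC=C)c(OC)c(CC=C)c(O)c3c(=O)c2OC(=O)c2ccccc2)cc1OC(=O)c1ccccc1
F7 | step 2 | methyl 3,5-dibromo-2,6-dihydroxy-4-methoxybenzoate | COC(=O)c1c(O)c(Br)c(OC)c(Br)c1O
F8 | step 6 | ethyl 2-bromo-3-[3-(benzoyloxy)-4-methoxyphenyl]-3-oxopropanoate (racemic) | CCOC(=O)C(Br)C(=O)c1ccc(OC)c(OC(=O)c2ccccc2)c1
F0 | step 3 | none | none
A1 | alternative 1 | 1-[4-methoxy-2,6-bis(methoxymethoxy)-3,5-bis(3-methylbut-2-enyl)phenyl]-2-(methoxymethoxy)-3-[4-methoxy-3-(methoxymethoxy)phenyl]propane-1,3-dione (racemic, enolizable) | COCOc1cc(C(=O)C(OCOC)C(=O)c2c(OCOC)c(CC=C(C)C)c(OC)c(CC=C(C)C)c2OCOC)ccc1OC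
A2 | alternative 1 | 2-iodo-5-methoxy-1,3-bis(methoxymethoxy)-4,6-bis(3-methylbut-2-enyl)benzene | COCOc1c(I)c(OCOC)c(CC=C(C)C)c(OC)c1CC=C(C)C
A3 | alternative 1 | 2-(methoxymethoxy)-1-[4-methoxy-3-(methoxymethoxy)phenyl]ethanone | COCOCC(=O)c1ccc(OC)c(OCOC)c1
A4 | alternative 1 | carbon monoxide | [C-]#[O+]
A5 | alternative 2 | 3-methoxy-2,4-bis(3-methylbut-2-enyl)-5-(triisopropylsilyloxy)phenol | COc1c(CC=C(C)C)c(O)cc(O[Si](C(C)C)(C(C)C)C(C)C)c1CC=C(C)C
A6 | alternative 2 | 2-(3-methylbut-2-enyl)-3-(triisopropylsilyloxy)cyclobut-2-en-1-one | CC(C)=CCC1=C(O[Si](C(C)C)(C(C)C)C(C)C)CC1=O
A7 | alternative 2 | 1-methoxy-5-methylhex-4-en-1-yne | COC#CCC=C(C)C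
A8 | alternative 3 | 3,5-diacetoxy-2-(3-acetoxy-4-methoxyphenyl)-7-methoxy-6,8-bis(3-methylbut-2-enyl)chromen-4-one | CC(C)=CCc1c(OC)c(CC=C(C)C)c2oc(-c3ccc(OC)c(OC(C)=O)c3)c(OC(C)=O)c(=O)c2c1OC(C)=O
A9 | alternative 3 | 3,5-diacetoxy-2-(3-acetoxy-4-methoxyphenyl)-7-methoxy-6,8-di(prop-2-enyl)chromen-4-one | C=CCc1c(OC)c(CC=C)c2oc(-c3ccc(OC)c(OC(C)=O)c3)c(OC(C)=O)c(=O)c2c1OC(C)=O
A10 | alternative 3 | 2-methylbut-2-ene | CC=C(C)C
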